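**Retrosynthetic overview**
1. Target ⇐ Mo(0) N–O cleavage and hydrolysis of a Δ2-isoxazoline that masks the aldol unit C1(=O)–C10(Me)–C9(OH) (step 15) ⇐ methacrylation of the free C8–OH (step 14).
2. Isoxazoline-bridged macrocycle ⇐ Mg-alkoxide-directed intramolecular nitrile oxide–alkene cycloaddition (step 13). It forms C1–C10 and O–C9 and closes the ten-membered carbocycle C1–C10 last. The enabling feature is the 1,3-keto-alcohol C1/C9 with cis C9–OH/C10–Me, flanked by the C8 oxygen: this is the retron of an (E)-propenyl group next to an allylic alkoxide.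
3. Acyclic precursor ⇐ ligand-controlled (E)-propenylzinc addition to a C8 aldehyde on the butenolide carbon C7; the C1 oxime comes from a silyl-protected alcohol.
4. Butenolide (O, C6, C7, C11, C12) ⇐ vinylcuprate syn-addition, iodination and lactonisation of an epoxy γ-hydroxy ynoate, then Stille hydroxymethylation for C13.
5. Epoxy alcohol ⇐ Zn–ProPhenol alkynylation of an (E)-enal (sets C6) and OH-directed threo epoxidation (sets C4, C5). Ring order: oxirane (step 4) → butenolide (step 5) → ten-membered carbocycle (step 13); the isoxazoline formed with it is temporary.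

Key step: step 13

Remark (atom labels): germacranolide numbering is used. C1 ring ketone; C2, C3 the two CH2; C4(Me = C15)/C5 the oxirane carbons; C6 lactone O–CH; C7=C11 butenolide C=C; C12 lactone C=O; C13 CH2OAc; C8 CH–O-methacryloyl; C9 CHOH; C10 CHMe (Me = C14).
Assumption: the ligand enantiomers in steps 3 and 9 are named by the usual sense of induction of these catalysts; if the opposite face is delivered, the antipodal ligand is used. The E/Z geometry of oxime 20 is irrelevant.

**Step 1**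
Reactants: 1 tert-butyldimethyl(pent-4-yn-1-yloxy)silane
Product: 4 (2E)-6-[(tert-butyldimethylsilyl)oxy]-3-methylhex-2-en-1-ol, via alkenyldimethylalane 2 (not isolated), via lithium alkenylalanate 3 (not isolated)
Conditions: Me3Al (2 equiv), Cp2ZrCl2 (20 mol%), CH2Cl2, 0 °C → rt; evaporate; n-BuLi, THF, −78 °C; (CH2O)n, → rt; aq. Rochelle salt
Reagents that add atoms: trimethylaluminium, C[Al](C)C; paraformaldehyde (as formaldehyde), C=O
Why: Negishi Zr-catalysed carboalumination adds Me and Al syn across the terminal alkyne (Al on the terminal carbon) and the alanate is hydroxymethylated with retention, so the C4=C5 bond should form E-trisubstituted with C15 in place.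

**Step 2**
Reactants: 4 (2E)-6-[(tert-butyldimethylsilyl)oxy]-3-methylhex-2-en-1-ol
Product: 5 (2E)-6-[(tert-butyldimethylsilyl)oxy]-3-methylhex-2-enal
Conditions: MnO2 (excess), CH2Cl2, rt
Reagents that add atoms: none
Why: MnO2 allylic alcohol oxidation should give the enal without E/Z erosion.

**Step 3**
Reactants: 5 (2E)-6-[(tert-butyldimethylsilyl)oxy]-3-methylhex-2-enal; 6 methyl propiolate
Product: 7 methyl (4R,5E)-9-[(tert-butyldimethylsilyl)oxy]-4-hydroxy-6-methylnon-5-en-2-ynoate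
Conditions: 6 (3 equiv), Me2Zn (3 equiv), (S,S)-ProPhenol (10 mol%), Ph3P=O (20 mol%), toluene, 0 °C
Reagents that add atoms: methyl propiolate (6), C#CC(=O)OC
Why: Zn–ProPhenol (Trost) asymmetric alkynylation of an enal; the dinuclear zinc catalyst should deliver the alkynyl group to the Si face and set C6 (4R in 7) under ligand control.

**Step 4**
Reactants: 7 methyl (4R,5E)-9-[(tert-butyldimethylsilyl)oxy]-4-hydroxy-6-methylnon-5-en-2-ynoate
Product: 8 methyl (4S)-4-[(2R,3R)-3-{3-[(tert-butyldimethylsilyl)oxy]propyl}-3-methyloxiran-2-yl]-4-hydroxybut-2-ynoate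
Conditions: mCPBA, NaHCO3, CH2Cl2, 0 °C
Reagents that add atoms: mCPBA, OOC(=O)c1cccc(Cl)c1
Why: Hydroxyl-directed (Henbest-type) peracid epoxidation: A(1,3) strain from the cis C15 methyl keeps C6–H in the alkene plane, so the hydrogen-bonded peracid should attack the face carrying OH and give the threo epoxy alcohol, setting C4 and C5 from C6 and closing the oxirane.

**Step 5**
Reactants: 8 methyl (4S)-4-[(2R,3R)-3-{3-[(tert-butyldimethylsilyl)oxy]propyl}-3-methyloxiran-2-yl]-4-hydroxybut-2-ynoate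
Product: 11 (5S)-5-[(2R,3R)-3-{3-[(tert-butyldimethylsilyl)oxy]propyl}-3-methyloxiran-2-yl]-4-ethenyl-3-iodofuran-2(5H)-one, via alkenylcuprate adduct 9 (not isolated), via iodo hydroxy ester 10 (not isolated)
Conditions: vinylMgBr (3.2 equiv), CuBr·SMe2 (1.6 equiv), THF, −78 °C; I2, THF, −78 → −20 °C; cold aq. Na2S2O3/NH4Cl
Reagents that add atoms: vinylmagnesium bromide, C=C[Mg]Br; iodine, II
Why: syn-Carbocupration of the ynoate puts vinyl on C7 and copper on C11, iodinolysis proceeds with retention, and the C6 alkoxide, now cis to the ester, lactonises (conjugate addition–iodination–lactonisation cascade), which should close the butenolide with C6 untouched.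

**Step 6**
Reactants: 11 (5S)-5-[(2R,3R)-3-{3-[(tert-butyldimethylsilyl)oxy]propyl}-3-methyloxiran-2-yl]-4-ethenyl-3-iodofuran-2(5H)-one
Product: 12 (5S)-5-[(2R,3R)-3-{3-[(tert-butyldimethylsilyl)oxy]propyl}-3-methyloxiran-2-yl]-4-ethenyl-3-(hydroxymethyl)furan-2(5H)-one
Conditions: Bu3SnCH2OH (1.5 equiv), Pd(PPh3)4 (5 mol%), dioxane, 80 °C
Reagents that add atoms: (tributylstannyl)methanol, OC[Sn](CCCC)(CCCC)CCCC
Why: Stille–Kosugi coupling of the α-iodobutenolide with (tributylstannyl)methanol should install C13 as CH2OH; oxirane, diene and silyl ether are inert to Pd(0).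

**Step 7**
Reactants: 12 (5S)-5-[(2R,3R)-3-{3-[(tert-butyldimethylsilyl)oxy]propyl}-3-methyloxiran-2-yl]-4-ethenyl-3-(hydroxymethyl)furan-2(5H)-one
Product: 13 {(5S)-5-[(2R,3R)-3-{3-[(tert-butyldimethylsilyl)oxy]propyl}-3-methyloxiran-2-yl]-4-ethenyl-2-oxo-2,5-dihydrofuran-3-yl}methyl acetate
Conditions: Ac2O, pyridine, DMAP (cat.), CH2Cl2, 0 °C
Reagents that add atoms: acetic anhydride, CC(=O)OC(C)=O
Why: Standard DMAP-catalysed acetylation of the primary allylic alcohol.

**Step 8**
Reactants: 13 {(5S)-5-[(2R,3R)-3-{3-[(tert-butyldimethylsilyl)oxy]propyl}-3-methyloxiran-2-yl]-4-ethenyl-2-oxo-2,5-dihydrofuran-3-yl}methyl acetate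
Product: 15 {(5S)-5-[(2R,3R)-3-{3-[(tert-butyldimethylsilyl)oxy]propyl}-3-methyloxiran-2-yl]-4-formyl-2-oxo-2,5-dihydrofuran-3-yl}methyl acetate, via secondary ozonide 14 (not isolated)
Conditions: O3, CH2Cl2, −78 °C (Sudan Red endpoint); PPh3, → rt
Reagents that add atoms: ozone, [O-][O+]=O
Why: Ozonolysis with reductive work-up; the terminal vinyl group is far more reactive towards ozone than the tetrasubstituted, ester-conjugated butenolide C=C, so only C8=CH2 should be cleaved to the C8 aldehyde.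

**Step 9**
Reactants: 15 {(5S)-5-[(2R,3R)-3-{3-[(tert-butyldimethylsilyl)oxy]propyl}-3-methyloxiran-2-yl]-4-formyl-2-oxo-2,5-dihydrofuran-3-yl}methyl acetate; 16 propyne
Product: 17 {(5S)-5-[(2R,3R)-3-{3-[(tert-butyldimethylsilyl)oxy]propyl}-3-methyloxiran-2-yl]-4-[(1S,2E)-1-hydroxybut-2-en-1-yl]-2-oxo-2,5-dihydrofuran-3-yl}methyl acetate
Conditions: 16, Cp2Zr(H)Cl, CH2Cl2, rt; Me2Zn, toluene, −65 °C; (−)-MIB (10 mol%); then 15, −30 → 0 °C
Reagents that add atoms: propyne (16), CC#C
Why: Hydrozirconation of propyne, Zr-to-Zn transmetalation and amino-alcohol-catalysed 1,2-addition (Wipf–Oppolzer alkenylzinc addition) should deliver the (E)-propenyl group to the Si face of the aldehyde under ligand control and set C8 (1S in 17); the non-basic zinc reagent should spare esters, oxirane and the acidic C6–H.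

**Step 10**
Reactants: 17 {(5S)-5-[(2R,3R)-3-{3-[(tert-butyldimethylsilyl)oxy]propyl}-3-methyloxiran-2-yl]-4-[(1S,2E)-1-hydroxybut-2-en-1-yl]-2-oxo-2,5-dihydrofuran-3-yl}methyl acetate
Product: 18 {(5S)-4-[(1S,2E)-1-hydroxybut-2-en-1-yl]-5-[(2R,3R)-3-(3-hydroxypropyl)-3-methyloxiran-2-yl]-2-oxo-2,5-dihydrofuran-3-yl}methyl acetate
Conditions: HF·pyridine, pyridine, THF, 0 °C
Reagents that add atoms: none
Why: Buffered HF·pyridine cleaves the primary TBS ether; oxirane, acetate and allylic alcohol should tolerate these conditions.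

**Step 11**
Reactants: 18 {(5S)-4-[(1S,2E)-1-hydroxybut-2-en-1-yl]-5-[(2R,3R)-3-(3-hydroxypropyl)-3-methyloxiran-2-yl]-2-oxo-2,5-dihydrofuran-3-yl}methyl acetate
Product: 19 {(5S)-4-[(1S,2E)-1-hydroxybut-2-en-1-yl]-5-[(2R,3R)-3-methyl-3-(3-oxopropyl)oxiran-2-yl]-2-oxo-2,5-dihydrofuran-3-yl}methyl acetate
Conditions: TEMPO (10 mol%), PhI(OAc)2 (1.1 equiv), CH2Cl2, rt
Reagents that add atoms: none
Why: TEMPO/PhI(OAc)2 oxoammonium oxidation is strongly sterically controlled, so the unhindered primary alcohol should be oxidised to the C1 aldehyde while the hindered secondary allylic C8–OH stays.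

**Step 12**
Reactants: 19 {(5S)-4-[(1S,2E)-1-hydroxybut-2-en-1-yl]-5-[(2R,3R)-3-methyl-3-(3-oxopropyl)oxiran-2-yl]-2-oxo-2,5-dihydrofuran-3-yl}methyl acetate
Product: 20 {(5S)-5-[(2R,3R)-3-[3-(hydroxyimino)propyl]-3-methyloxiran-2-yl]-4-[(1S,2E)-1-hydroxybut-2-en-1-yl]-2-oxo-2,5-dihydrofuran-3-yl}methyl acetate
Conditions: NH2OH·HCl, NaOAc, MeOH, 0 °C → rt
Reagents that add atoms: hydroxylamine hydrochloride, NO.Cl
Why: Buffered oxime condensation of the aliphatic aldehyde; the oxime geometry does not matter for the next step.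

**Step 13**
Reactants: 20 {(5S)-5-[(2R,3R)-3-[3-(hydroxyimino)propyl]-3-methyloxiran-2-yl]-4-[(1S,2E)-1-hydroxybut-2-en-1-yl]-2-oxo-2,5-dihydrofuran-3-yl}methyl acetate
Product: 23 8-hydroxy isoxazoline-bridged germacranolide (C1=N–O–C9 bridge; 13-OAc; 4,5-oxirane; 4R 5R 6S 8R 9R 10R), via hydroximoyl chloride 21 (not isolated), via nitrile oxide 22 (not isolated)
Conditions: NCS (1.05 equiv), pyridine (cat.), CH2Cl2, 0 °C → rt; cold aqueous wash, dry; dilute to 2 mM in CH2Cl2; EtMgBr (2.05 equiv), −78 °C → rt; aq. NH4Cl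
Reagents that add atoms: none
Why: Proposed new method: N-chlorination of the aldoxime and double deprotonation by EtMgBr should give a nitrile oxide at C1 tethered to the bromomagnesium C8-alkoxide; coordination of the nitrile-oxide oxygen to that magnesium holds the dipole over C9=C10, and a concerted suprafacial [3+2] cycloaddition forms O–C9 and C1–C10. The closest known reactions are the intermolecular magnesium-alkoxide-directed (Kanemasa-type) nitrile oxide cycloaddition to allylic alcohols and untemplated intramolecular nitrile oxide cycloadditions that close medium and large carbocycles in the bridged mode; their combination in one macrocyclisation is the new element. The ten-membered carbocycle closes through the C1–C10 bond in the bridged (3,5-spanning, bicyclo[7.2.1]) mode, and the temporary isoxazoline closes through the same bond plus O–C9. C9 is controlled by the C8 stereocentre through the chelate (C8–H in the alkene plane, O–Mg on the attacked face, so O–C9 forms syn to O–C8), and C10 follows from suprafacial addition to the (E)-propenyl group (C9–O and C10–Me cis on the ring after unmasking). The step needs regioselectivity for O–C9/C1–C10 over the fused nine-membered alternative and cyclisation over furoxan dimerisation; the chelate, the electronic bias of the allylic C–O alkene and 2 mM dilution should secure these. No other dipolarophile competes, because C4=C5 is already an oxirane and the butenolide C=C is tetrasubstituted and electron-poor.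

**Step 14**
Reactants: 23 8-hydroxy isoxazoline-bridged germacranolide
Product: 24 8-O-methacryloyl isoxazoline-bridged germacranolide (4R 5R 6S 8R 9R 10R)
Conditions: methacrylic anhydride (3 equiv), DMAP (0.3 equiv), Et3N, CH2Cl2, 0 °C → rt
Reagents that add atoms: methacrylic anhydride, C=C(C)C(=O)OC(=O)C(C)=C
Why: DMAP-catalysed acylation of the free C8–OH with retention; C9–O is still locked in the isoxazoline, so no regiochemical question and no acyl migration can arise.

**Step 15**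
Reactants: 24 8-O-methacryloyl isoxazoline-bridged germacranolide
Product: 26 CNP0185951.1 (4R 5R 6S 8R 9R 10S), via hydroxy imine 25 (not isolated)
Conditions: Mo(CO)6 (1.2 equiv), MeCN/H2O (10:1), 75 °C
Reagents that add atoms: water, O
Why: Mo(CO)6-mediated reductive N–O cleavage of the Δ2-isoxazoline gives the β-hydroxy imine, which should hydrolyse in the wet medium to the C1 ketone and free C9–OH without touching C10, the esters or the oxirane.

**Compound list**
1 | tert-butyldimethyl(pent-4-yn-1-yloxy)silane | C#CCCCO[Si](C)(C)C(C)(C)C | starting material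
2 | [(1E)-5-[(tert-butyldimethylsilyl)oxy]-2-methylpent-1-en-1-yl]dimethylalumane | C[Al](C)/C=C(\C)CCCO[Si](C)(C)C(C)(C)C | intermediate (not isolated)
3 | lithium butyl[(1E)-5-[(tert-butyldimethylsilyl)oxy]-2-methylpent-1-en-1-yl]dimethylaluminate | [Li+].CCCC[Al-](C)(C)/C=C(\C)CCCO[Si](C)(C)C(C)(C)C | intermediate (not isolated)
4 | (2E)-6-[(tert-butyldimethylsilyl)oxy]-3-methylhex-2-en-1-ol | OC/C=C(\C)CCCO[Si](C)(C)C(C)(C)C | intermediate
5 | (2E)-6-[(tert-butyldimethylsilyl)oxy]-3-methylhex-2-enal | O=C/C=C(\C)CCCO[Si](C)(C)C(C)(C)C | intermediate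
6 | methyl propiolate | C#CC(=O)OC | starting material
7 | methyl (4R,5E)-9-[(tert-butyldimethylsilyl)oxy]-4-hydroxy-6-methylnon-5-en-2-ynoate | COC(=O)C#C[C@H](O)/C=C(\C)CCCO[Si](C)(C)C(C)(C)C | intermediate
8 | methyl (4S)-4-[(2R,3R)-3-{3-[(tert-butyldimethylsilyl)oxy]propyl}-3-methyloxiran-2-yl]-4-hydroxybut-2-ynoate | COC(=O)C#C[C@H](O)[C@H]1O[C@]1(C)CCCO[Si](C)(C)C(C)(C)C | intermediate
9 | syn-carbocupration adduct of 8 (C11–Cu alkenyl(vinyl)cuprate; bromomagnesium C6-alkoxide) | COC(=O)/C([Cu-]C=C)=C(/C=C)[C@H](O[Mg]Br)[C@H]1O[C@]1(C)CCCO[Si](C)(C)C(C)(C)C.Br[Mg+] | intermediate (not isolated)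
10 | methyl (2E,4S)-3-ethenyl-4-hydroxy-2-iodo-4-[(2R,3R)-3-{3-[(tert-butyldimethylsilyl)oxy]propyl}-3-methyloxiran-2-yl]but-2-enoate (present as its alkoxide) | COC(=O)/C(I)=C(/C=C)[C@H](O)[C@H]1O[C@]1(C)CCCO[Si](C)(C)C(C)(C)C | intermediate (not isolated)
11 | (5S)-5-[(2R,3R)-3-{3-[(tert-butyldimethylsilyl)oxy]propyl}-3-methyloxiran-2-yl]-4-ethenyl-3-iodofuran-2(5H)-one | C=CC1=C(I)C(=O)O[C@@H]1[C@H]1O[C@]1(C)CCCO[Si](C)(C)C(C)(C)C | intermediate
12 | (5S)-5-[(2R,3R)-3-{3-[(tert-butyldimethylsilyl)oxy]propyl}-3-methyloxiran-2-yl]-4-ethenyl-3-(hydroxymethyl)furan-2(5H)-one | C=CC1=C(CO)C(=O)O[C@@H]1[C@H]1O[C@]1(C)CCCO[Si](C)(C)C(C)(C)C | intermediate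
13 | {(5S)-5-[(2R,3R)-3-{3-[(tert-butyldimethylsilyl)oxy]propyl}-3-methyloxiran-2-yl]-4-ethenyl-2-oxo-2,5-dihydrofuran-3-yl}methyl acetate | C=CC1=C(COC(C)=O)C(=O)O[C@@H]1[C@H]1O[C@]1(C)CCCO[Si](C)(C)C(C)(C)C | intermediate
14 | secondary ozonide (1,2,4-trioxolan-3-yl on C7) of 13; trioxolane carbon unassigned | O1COOC1C1=C(COC(C)=O)C(=O)O[C@@H]1[C@H]1O[C@]1(C)CCCO[Si](C)(C)C(C)(C)C | intermediate (not isolated)
15 | {(5S)-5-[(2R,3R)-3-{3-[(tert-butyldimethylsilyl)oxy]propyl}-3-methyloxiran-2-yl]-4-formyl-2-oxo-2,5-dihydrofuran-3-yl}methyl acetate | O=CC1=C(COC(C)=O)C(=O)O[C@@H]1[C@H]1O[C@]1(C)CCCO[Si](C)(C)C(C)(C)C | intermediate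
16 | propyne | CC#C | starting material
17 | {(5S)-5-[(2R,3R)-3-{3-[(tert-butyldimethylsilyl)oxy]propyl}-3-methyloxiran-2-yl]-4-[(1S,2E)-1-hydroxybut-2-en-1-yl]-2-oxo-2,5-dihydrofuran-3-yl}methyl acetate | C/C=C/[C@H](O)C1=C(COC(C)=O)C(=O)O[C@@H]1[C@H]1O[C@]1(C)CCCO[Si](C)(C)C(C)(C)C | intermediate
18 | {(5S)-4-[(1S,2E)-1-hydroxybut-2-en-1-yl]-5-[(2R,3R)-3-(3-hydroxypropyl)-3-methyloxiran-2-yl]-2-oxo-2,5-dihydrofuran-3-yl}methyl acetate | C/C=C/[C@H](O)C1=C(COC(C)=O)C(=O)O[C@@H]1[C@H]1O[C@]1(C)CCCO | intermediate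
19 | {(5S)-4-[(1S,2E)-1-hydroxybut-2-en-1-yl]-5-[(2R,3R)-3-methyl-3-(3-oxopropyl)oxiran-2-yl]-2-oxo-2,5-dihydrofuran-3-yl}methyl acetate | C/C=C/[C@H](O)C1=C(COC(C)=O)C(=O)O[C@@H]1[C@H]1O[C@]1(C)CCC=O | intermediate
20 | {(5S)-5-[(2R,3R)-3-[3-(hydroxyimino)propyl]-3-methyloxiran-2-yl]-4-[(1S,2E)-1-hydroxybut-2-en-1-yl]-2-oxo-2,5-dihydrofuran-3-yl}methyl acetate (E/Z oxime mixture) | C/C=C/[C@H](O)C1=C(COC(C)=O)C(=O)O[C@@H]1[C@H]1O[C@]1(C)CCC=NO | intermediate
21 | hydroximoyl chloride of 20 [3-chloro-3-(hydroxyimino)propyl side chain] | C/C=C/[C@H](O)C1=C(COC(C)=O)C(=O)O[C@@H]1[C@H]1O[C@]1(C)CCC(Cl)=NO | intermediate (not isolated)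
22 | C1 nitrile oxide as bromomagnesium C8-alkoxide | C/C=C/[C@H](O[Mg]Br)C1=C(COC(C)=O)C(=O)O[C@@H]1[C@H]1O[C@]1(C)CCC#[N+][O-] | intermediate (not isolated)
23 | 8-hydroxy isoxazoline-bridged germacranolide: isoxazoline C3 (= C1), C4 (= C10, methyl) and C5 (= C9) lie in the ten-membered carbocycle; 13-OAc; 4,5-oxirane; 4R 5R 6S 8R 9R 10R | O[C@@H]1C2=C(COC(C)=O)C(=O)O[C@@H]2[C@H]2O[C@]2(C)CCC(=NO3)[C@@H](C)[C@H]13 | intermediate
24 | 8-O-methacryloyl derivative of 23 (4R 5R 6S 8R 9R 10R) | C=C(C)C(=O)O[C@@H]1C2=C(COC(C)=O)C(=O)O[C@@H]2[C@H]2O[C@]2(C)CCC(=NO3)[C@@H](C)[C@H]13 | intermediate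
25 | C1 N–H ketimine with free C9–OH (β-hydroxy imine) | C=C(C)C(=O)O[C@@H]1C2=C(COC(C)=O)C(=O)O[C@@H]2[C@H]2O[C@]2(C)CCC(=N)[C@@H](C)[C@H]1O | intermediate (not isolated)
26 | CNP0185951.1 (4R 5R 6S 8R 9R 10S) | C=C(C)C(=O)O[C@@H]1C2=C(COC(C)=O)C(=O)O[C@@H]2[C@H]2O[C@]2(C)CCC(=O)[C@@H](C)[C@H]1O | target

**Step count and risk**
Total steps: 15. Longest linear sequence: 15 steps (from 1; the route is linear, with 6 and 16 entering as reagents).

Steps most likely to fail:

Step 13 (Proposed new method). The magnesium chelate may not survive in the macrocyclic transition state, which would erode facial or regiochemical control. The Lewis-acidic magnesium halide may open the oxirane, and dimerisation of the nitrile oxide may outrun ring closure. The fallback uses only known chemistry: the inherent anti ("inside alkoxy") preference of untemplated nitrile oxide cycloadditions to allylic silyl ethers, followed by a Mitsunobu inversion. It sets out from 15 and returns at 24. Aldehyde 15 is treated with the propenylzinc reagent and (+)-MIB to give the C8 epimer of 17, F1. Silylation (TBSOTf, 2,6-lutidine) gives the bis-silyl ether F2. Selective cleavage of the primary silyl ether (HF·pyridine, pyridine, 0 °C) gives alcohol F3, Dess–Martin oxidation gives aldehyde F4, and NH2OH·HCl/NaOAc gives oxime F5. Oxidation with PhI(OAc)2 at 2 mM generates the nitrile oxide F6, which should cyclise without a metal, the silyloxy group taking the inside position so that O–C9 forms anti to O–C8. This would give the silyl ether F7 with the required C9 and C10 and the epimeric C8. HF·pyridine then gives the 8-epi alcohol F8, and Mitsunobu esterification with methacrylic acid (PPh3, DIAD) inverts C8 and delivers 24.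

Step 5. The magnesium alkoxide next to the oxirane may trigger epoxide migration or halide opening. The alkenylcopper may also lose its geometry through the allenolate on warming, after which lactonisation cannot occur. The fallback separates conjugate addition from lactonisation so that no alkoxide is present; it sets out from 8 and returns at 11. Alcohol 8 is silylated (TMSCl, imidazole) to F11. Vinylcuprate addition at −78 °C gives the protected alkenylcuprate F12, and iodinolysis gives the protected iodo ester F13. K2CO3 in MeOH at 0 °C then removes the TMS group and lactonises to 11.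

Step 9. Facial selectivity may be poor on the hindered, electron-poor aldehyde, and conjugate addition or epimerisation at C6 through γ-deprotonation may compete. The fallback replaces the asymmetric addition by an oxidation–asymmetric reduction sequence; it sets out from 15 and returns at 17. Nozaki–Hiyama–Kishi addition of (E)-1-iodoprop-1-ene (CrCl2, cat. NiCl2, DMSO) gives the C8 epimer mixture F9. Dess–Martin oxidation gives the C8 ketone F10. CBS reduction ((R)-Me-CBS, catecholborane, −78 °C) should deliver hydride to the Re face and give 17.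

Further compounds
F1 | step 13 | {(5S)-5-[(2R,3R)-3-{3-[(tert-butyldimethylsilyl)oxy]propyl}-3-methyloxiran-2-yl]-4-[(1R,2E)-1-hydroxybut-2-en-1-yl]-2-oxo-2,5-dihydrofuran-3-yl}methyl acetate (C8 epimer of 17) | C/C=C/[C@@H](O)C1=C(COC(C)=O)C(=O)O[C@@H]1[C@H]1O[C@]1(C)CCCO[Si](C)(C)C(C)(C)C
F2 | step 13 | C8-O-TBS ether of F1 | C/C=C/[C@@H](O[Si](C)(C)C(C)(C)C)C1=C(COC(C)=O)C(=O)O[C@@H]1[C@H]1O[C@]1(C)CCCO[Si](C)(C)C(C)(C)C
F3 | step 13 | primary alcohol from F2 (C8-OTBS kept) | C/C=C/[C@@H](O[Si](C)(C)C(C)(C)C)C1=C(COC(C)=O)C(=O)O[C@@H]1[C@H]1O[C@]1(C)CCCO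
F4 | step 13 | C1 aldehyde from F3 | C/C=C/[C@@H](O[Si](C)(C)C(C)(C)C)C1=C(COC(C)=O)C(=O)O[C@@H]1[C@H]1O[C@]1(C)CCC=O
F5 | step 13 | C1 aldoxime from F4 | C/C=C/[C@@H](O[Si](C)(C)C(C)(C)C)C1=C(COC(C)=O)C(=O)O[C@@H]1[C@H]1O[C@]1(C)CCC=NO
F6 | step 13 | C1 nitrile oxide from F5 | C/C=C/[C@@H](O[Si](C)(C)C(C)(C)C)C1=C(COC(C)=O)C(=O)O[C@@H]1[C@H]1O[C@]1(C)CCC#[N+][O-]
F7 | step 13 | 8-epi isoxazoline-bridged germacranolide, C8-O-TBS ether | CC(C)(C)[Si](C)(C)O[C@H]1C2=C(COC(C)=O)C(=O)O[C@@H]2[C@H]2O[C@]2(C)CCC(=NO3)[C@@H](C)[C@H]13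
F8 | step 13 | 8-epi-23 (free C8–OH) | O[C@H]1C2=C(COC(C)=O)C(=O)O[C@@H]2[C@H]2O[C@]2(C)CCC(=NO3)[C@@H](C)[C@H]13
F9 | step 9 | C8 epimer mixture of 17 | C/C=C/C(O)C1=C(COC(C)=O)C(=O)O[C@@H]1[C@H]1O[C@]1(C)CCCO[Si](C)(C)C(C)(C)C
F10 | step 9 | C8 ketone: {(5S)-4-[(2E)-but-2-enoyl]-5-[(2R,3R)-3-{3-[(tert-butyldimethylsilyl)oxy]propyl}-3-methyloxiran-2-yl]-2-oxo-2,5-dihydrofuran-3-yl}methyl acetate | C/C=C/C(=O)C1=C(COC(C)=O)C(=O)O[C@@H]1[C@H]1O[C@]1(C)CCCO[Si](C)(C)C(C)(C)C
F11 | step 5 | C6-O-trimethylsilyl ether of 8 | COC(=O)C#C[C@H](O[Si](C)(C)C)[C@H]1O[C@]1(C)CCCO[Si](C)(C)C(C)(C)C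
F12 | step 5 | syn-carbocupration adduct of F11 (bromomagnesium alkenyl(vinyl)cuprate) | COC(=O)/C([Cu-]C=C)=C(/C=C)[C@H](O[Si](C)(C)C)[C@H]1O[C@]1(C)CCCO[Si](C)(C)C(C)(C)C.Br[Mg+]
F13 | step 5 | C6-O-trimethylsilyl ether of 10 | COC(=O)/C(I)=C(/C=C)[C@H](O[Si](C)(C)C)[C@H]1O[C@]1(C)CCCO[Si](C)(C)C(C)(C)C
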